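**Plan**

- Cuts (target numbering of the core: C1 ketone carbon, C3 carbinol carbon, C4 aroyl-bearing carbon; rings A/B = tetralone, ring C = resorcinol with primed locants, ring D = pyranone): first the C6'–CH2 and C1'–C(=O) bonds of ring C together, then the C(=O)–CH2 bond to ring D, then C3–C4 and O3–C(=O) of a β-lactone.
- Enabling feature: on ring C the acyl-bearing C1' and the CH2-bearing C6' are neighbours and C1' sits beside the oxygenated C2', while the CH2 lies between the ketone carbonyl and C6 of ring D. A 3,5-dioxygenated benzyne can therefore enter the C(=O)–CH2 σ bond of a pyranonylmethyl ketone (a vinylogous β-keto ester) and deliver ring C with both neighbours at once.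
- Forward: ring A is bought; ring B closes by catalytic asymmetric aldol-lactonisation of a keto acid; the cis β-lactone acylates the 6-methyl anion of ring D; ring C is then inserted as the aryne.
- Stereochemistry: C4 (S) comes from the isothiourea-bound enolate, C3 (R) from the obligatory cis fusion of the β-lactone, which also places hydroxyl and acyl cis.
- Helpers: the β-lactone (temporary ring and acyl donor), C1 held as CH2 and O3 capped as a benzyloxymethyl ether through the basic steps; C1 is then oxidised with DDQ and all six protecting groups fall in one hydrogenolysis.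

Key step: step 12

Assumption: the facial sense of (S)-HBTM is taken from the usual model for isothiourea-bound (Z)-ammonium enolates (enolate oxygen syn to sulfur, electrophile anti to the C2 phenyl group), which predicts (S) at C4; if the sense proved opposite, the mirror-image catalyst would be used.

**Route**

Step 1
Reactants: 1 methyl 2-(3,5-dihydroxyphenyl)acetate
Product: 2 methyl 2-[3,5-bis(benzyloxy)phenyl]acetate
Conditions: BnBr, K2CO3, acetone, reflux
Reagents that add atoms: benzyl bromide BrCc1ccccc1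
Why: Williamson etherification of both phenols with a carbonate base that does not deprotonate the ester α-CH2.

Step 2
Reactants: 2 methyl 2-[3,5-bis(benzyloxy)phenyl]acetate
Product: 3 methyl 2-[3,5-bis(benzyloxy)-2-iodophenyl]acetate
Conditions: N-iodosuccinimide, CF3CO2H (cat.), MeCN, 0 °C to rt
Reagents that add atoms: N-iodosuccinimide O=C1CCC(=O)N1I
Why: Electrophilic aromatic iodination should go to the ring position ortho to one benzyloxy group and para to the other, which is less hindered than the position between the two ethers.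

Step 3
Reactants: 3 methyl 2-[3,5-bis(benzyloxy)-2-iodophenyl]acetate; 4 but-3-en-2-ol (racemic)
Product: 5 methyl 2-[3,5-bis(benzyloxy)-2-(3-oxobutyl)phenyl]acetate
Conditions: Pd(OAc)2 (cat.), Bu4NCl, NaHCO3, DMF, 60 °C
Reagents that add atoms: none
Why: Heck reaction with an allylic alcohol, in which the arylpalladium adds to the terminal alkene carbon and β-hydride elimination toward the carbinol gives the enol and hence the methyl ketone directly, the stereocentre of 4 being destroyed.

Step 4
Reactants: 5 methyl 2-[3,5-bis(benzyloxy)-2-(3-oxobutyl)phenyl]acetate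
Product: 6 2-[3,5-bis(benzyloxy)-2-(3-oxobutyl)phenyl]acetic acid
Conditions: LiOH, THF/H2O, 0 °C to rt; then 1 M HCl
Reagents that add atoms: lithium hydroxide [Li+].[OH-]
Why: Ester saponification, which should be faster than any aldol chemistry of the ketone in cold aqueous base.

Step 5
Reactants: 6 2-[3,5-bis(benzyloxy)-2-(3-oxobutyl)phenyl]acetic acid
Product: 8 (3R,4S)-β-lactone of 6,8-bis(benzyloxy)-3-hydroxy-3-methyl-1,2,3,4-tetrahydronaphthalene-4-carboxylic acid (target numbering; C4 carboxyl closed onto O3; cis-fused), via mixed tosyl anhydride 7 (not isolated)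
Conditions: TsCl, iPr2NEt, LiCl, (S)-HBTM [(2S)-2-phenyl-3,4-dihydro-2H-pyrimido[2,1-b][1,3]benzothiazole, 20 mol %], CH2Cl2, 23 °C
Reagents that add atoms: none
Why: Nucleophile-catalysed aldol-lactonisation of a keto acid, in which the catalyst-bound (Z)-ammonium enolate attacks the methyl ketone on the face away from the catalyst phenyl group to set C4 as S, and the alkoxide can only close the four-membered ring onto the acylammonium when it is cis, which sets C3 as R and forms ring B.

Step 6
Reactants: 9 4-hydroxy-6-methyl-2H-pyran-2-one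
Product: 10 4-(benzyloxy)-6-methyl-2H-pyran-2-one
Conditions: BnOH, PPh3, diisopropyl azodicarboxylate, THF, 0 °C to rt
Reagents that add atoms: benzyl alcohol OCc1ccccc1
Why: Mitsunobu etherification of the acidic 4-hydroxyl (a vinylogous carboxylic acid) should give O-alkylation and avoid the C3-alkylation seen with benzyl halides and base.

Step 7
Reactants: 8 the (3R,4S)-β-lactone; 10 4-(benzyloxy)-6-methyl-2H-pyran-2-one
Product: 12 4-(benzyloxy)-6-{2-[(1S,2R)-5,7-bis(benzyloxy)-2-hydroxy-2-methyl-1,2,3,4-tetrahydronaphthalen-1-yl]-2-oxoethyl}-2H-pyran-2-one, via lithiated pyranone 11 (not isolated)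
Conditions: 10 (2.2 equiv), LiN(SiMe3)2 (2.2 equiv), THF, −78 °C; then 8, −78 °C; AcOH quench at −78 °C
Reagents that add atoms: none
Why: Lateral lithiation of the 6-methyl group (vinylogous ester) followed by Claisen-type C-acylation through acyl–oxygen cleavage of the strained β-lactone, which touches neither stereocentre and leaves hydroxyl and acyl cis, while the second equivalent of anion stores the product as its enolate and so disfavours retro-aldol cleavage.

Step 8
Reactants: 12 the hydroxy ketone from step 7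
Product: 13 4-(benzyloxy)-6-{2-[(1S,2R)-5,7-bis(benzyloxy)-2-[(benzyloxy)methoxy]-2-methyl-1,2,3,4-tetrahydronaphthalen-1-yl]-2-oxoethyl}-2H-pyran-2-one
Conditions: BnOCH2Cl, iPr2NEt, Bu4NI (cat.), CH2Cl2, 40 °C; then 0.5 M HCl, THF, 0 °C
Reagents that add atoms: benzyl chloromethyl ether ClCOCc1ccccc1
Why: Alkoxymethylation of the tertiary alcohol under amine base, where any enol acetal formed at the acidic CH2 is returned to the ketone by the dilute acid wash and the alkyl acetal is kept.

Step 9
Reactants: 14 3,5-bis(benzyloxy)phenol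
Product: 15 3,5-bis(benzyloxy)phenyl N-(propan-2-yl)carbamate
Conditions: iPrNCO, Et3N (cat.), CH2Cl2, rt
Reagents that add atoms: isopropyl isocyanate CC(C)N=C=O
Why: Carbamoylation of the phenol by addition to the isocyanate installs a strong ortho-directing group that can later be removed under mild base.

Step 10
Reactants: 15 3,5-bis(benzyloxy)phenyl N-(propan-2-yl)carbamate
Product: 19 3,5-bis(benzyloxy)-2-(trimethylsilyl)phenyl N-(propan-2-yl)carbamate, via N-silyl carbamate 16 (not isolated), via ortho-lithiated carbamate 17 (not isolated), via C-silylated N-silyl carbamate 18 (not isolated)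
Conditions: tBuMe2SiOTf, TMEDA, Et2O, 0 °C to rt; n-BuLi, TMEDA, −78 °C; Me3SiCl, −78 °C to rt; aq. NaHSO4
Reagents that add atoms: chlorotrimethylsilane C[Si](C)(C)Cl
Why: Directed ortho-metalation after in situ N-silylation, with lithiation at the carbon flanked by the carbamate oxygen and a benzyloxy group (the two such positions are equivalent by symmetry), silyl quench and loss of the N-silyl group on work-up.

Step 11
Reactants: 19 3,5-bis(benzyloxy)-2-(trimethylsilyl)phenyl N-(propan-2-yl)carbamate
Product: 21 3,5-bis(benzyloxy)-2-(trimethylsilyl)phenyl trifluoromethanesulfonate, via silyl phenol 20 (not isolated)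
Conditions: Et2NH, DBU, MeCN, 40 °C; then PhNTf2, rt
Reagents that add atoms: N-phenylbis(trifluoromethanesulfonimide) O=S(=O)(N(c1ccccc1)S(=O)(=O)C(F)(F)F)C(F)(F)F
Why: Base-induced E1cB cleavage of the N–H carbamate (the isocyanate is trapped by Et2NH) gives the phenoxide, which is triflated in the same flask, the standard route to ortho-silylaryl triflates.

Step 12
Reactants: 13 the benzyloxymethyl-protected pyranonylmethyl ketone; 21 3,5-bis(benzyloxy)-2-(trimethylsilyl)phenyl trifluoromethanesulfonate
Product: 24 4-(benzyloxy)-6-{3,5-bis(benzyloxy)-2-[(1S,2R)-5,7-bis(benzyloxy)-2-[(benzyloxy)methoxy]-2-methyl-1,2,3,4-tetrahydronaphthalene-1-carbonyl]benzyl}-2H-pyran-2-one, via aryne 22 (not isolated), via benzocyclobutenol adduct 23 (not isolated)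
Conditions: CsF, MeCN, 60 °C (21 in slight excess)
Reagents that add atoms: none
Why: Proposed new method: fluoride releases 3,5-bis(benzyloxy)benzyne 22 from 21 and generates the enolate of 13 at the CH2 between the ketone and pyranone C6; the enolate carbon adds to the aryne, the resulting aryl anion closes onto the ketone carbonyl to give benzocyclobutenoxide 23, and alkoxide-driven opening of the strained ring cleaves the former C(=O)–CH2 bond to give the aryl ketone and a benzylic anion stabilised by the pyranone, which is protonated. The closest known reaction type is the acyl-alkylation of arynes by σ-insertion into the C–C bond of β-keto esters (also β-diketones and malonates); the untested element is that the departing carbanion is stabilised through the pyranone as a vinylogous ester instead of by an ester directly. No ring of the product is closed: the only ring formed is the transient cyclobutene, by 4-exo-trig attack of the aryl anion on the carbonyl, and it is opened again in the same operation. No stereocentre is created; C3 and C4 are carried through, because C4–H is less acidic than the CH2 that is enolised and the capped O3 cannot start a retro-aldol cleavage. The step needs regioselective addition to the aryne, which the benzyloxy group beside the triple bond secures: its inductive pull widens the angle at the distal aryne carbon and makes that carbon the electrophilic site, so it takes the CH2 while the anion develops ortho to oxygen, and the acyl group ends between OBn and CH2 as in ring C. It also needs C-attack at the central carbon of the extended enolate, the site flanked by both acceptors, and ring opening toward the CH2, the only cleavage that releases a doubly stabilised carbanion.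

Step 13
Reactants: 24 the protected tetralin from step 12
Product: 26 (3R,4S)-6,8-bis(benzyloxy)-4-{2,4-bis(benzyloxy)-6-{[4-(benzyloxy)-2-oxo-2H-pyran-6-yl]methyl}benzoyl}-3-[(benzyloxy)methoxy]-3-methyl-3,4-dihydronaphthalen-1(2H)-one, via benzylic alcohol 25 (not isolated)
Conditions: DDQ (2.5 equiv), 1,4-dioxane/H2O, rt
Reagents that add atoms: water O
Why: DDQ benzylic oxidation by hydride abstraction, selective because only the C1 methylene is ortho and para to benzyloxy groups (at C8 and C6) and gives a stabilised cation that water captures before a second oxidation to the aryl ketone, whereas C4–H and the ring C CH2 are meta to the ethers and next to a carbonyl or the electron-poor pyranone.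

Step 14
Reactants: 26 the fully protected tetralone
Product: 28 (3R,4S)-4-{2,4-dihydroxy-6-[(4-hydroxy-2-oxo-2H-pyran-6-yl)methyl]benzoyl}-3,6,8-trihydroxy-3-methyl-3,4-dihydronaphthalen-1(2H)-one (CNP0197349.1), via hemiformal 27 (not isolated)
Conditions: H2 (1 atm), Pd/C, EtOAc/MeOH, rt; filtration and evaporation without acid or base
Reagents that add atoms: none
Why: Hydrogenolysis of the five benzyl ethers and of the benzyloxymethyl acetal (whose hemiformal loses formaldehyde) under neutral conditions, so that the β-hydroxy ketone should neither dehydrate to the naphthol nor epimerise at C4, and the C3–O bond, not being benzylic, is kept.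

**Compound list**

1 | methyl 2-(3,5-dihydroxyphenyl)acetate | COC(=O)Cc1cc(O)cc(O)c1 | starting material
2 | methyl 2-[3,5-bis(benzyloxy)phenyl]acetate | COC(=O)Cc1cc(OCc2ccccc2)cc(OCc2ccccc2)c1 | intermediate
3 | methyl 2-[3,5-bis(benzyloxy)-2-iodophenyl]acetate | COC(=O)Cc1cc(OCc2ccccc2)cc(OCc2ccccc2)c1I | intermediate
4 | but-3-en-2-ol (racemic) | CC(O)C=C | starting material
5 | methyl 2-[3,5-bis(benzyloxy)-2-(3-oxobutyl)phenyl]acetate | COC(=O)Cc1cc(OCc2ccccc2)cc(OCc2ccccc2)c1CCC(C)=O | intermediate
6 | 2-[3,5-bis(benzyloxy)-2-(3-oxobutyl)phenyl]acetic acid | OC(=O)Cc1cc(OCc2ccccc2)cc(OCc2ccccc2)c1CCC(C)=O | intermediate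
7 | mixed anhydride of 6 with 4-methylbenzenesulfonic acid | Cc1ccc(cc1)S(=O)(=O)OC(=O)Cc1cc(OCc2ccccc2)cc(OCc2ccccc2)c1CCC(C)=O | intermediate
8 | (3R,4S)-β-lactone of 6,8-bis(benzyloxy)-3-hydroxy-3-methyl-1,2,3,4-tetrahydronaphthalene-4-carboxylic acid (target numbering, cis-fused) | C[C@@]1(OC2=O)CCc3c(OCc4ccccc4)cc(OCc4ccccc4)cc3[C@@H]12 | intermediate
9 | 4-hydroxy-6-methyl-2H-pyran-2-one | Cc1cc(O)cc(=O)o1 | starting material
10 | 4-(benzyloxy)-6-methyl-2H-pyran-2-one | Cc1cc(OCc2ccccc2)cc(=O)o1 | intermediate
11 | [4-(benzyloxy)-2-oxo-2H-pyran-6-yl]methyllithium | [Li]Cc1cc(OCc2ccccc2)cc(=O)o1 | intermediate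
12 | 4-(benzyloxy)-6-{2-[(1S,2R)-5,7-bis(benzyloxy)-2-hydroxy-2-methyl-1,2,3,4-tetrahydronaphthalen-1-yl]-2-oxoethyl}-2H-pyran-2-one | C[C@@]1(O)CCc2c(OCc3ccccc3)cc(OCc3ccccc3)cc2[C@@H]1C(=O)Cc1cc(OCc2ccccc2)cc(=O)o1 | intermediate
13 | 4-(benzyloxy)-6-{2-[(1S,2R)-5,7-bis(benzyloxy)-2-[(benzyloxy)methoxy]-2-methyl-1,2,3,4-tetrahydronaphthalen-1-yl]-2-oxoethyl}-2H-pyran-2-one | C[C@@]1(OCOCc2ccccc2)CCc2c(OCc3ccccc3)cc(OCc3ccccc3)cc2[C@@H]1C(=O)Cc1cc(OCc2ccccc2)cc(=O)o1 | intermediate
14 | 3,5-bis(benzyloxy)phenol | Oc1cc(OCc2ccccc2)cc(OCc2ccccc2)c1 | starting material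
15 | 3,5-bis(benzyloxy)phenyl N-(propan-2-yl)carbamate | CC(C)NC(=O)Oc1cc(OCc2ccccc2)cc(OCc2ccccc2)c1 | intermediate
16 | 3,5-bis(benzyloxy)phenyl N-[tert-butyl(dimethyl)silyl]-N-(propan-2-yl)carbamate | CC(C)N([Si](C)(C)C(C)(C)C)C(=O)Oc1cc(OCc2ccccc2)cc(OCc2ccccc2)c1 | intermediate
17 | 2-lithio derivative of 16 (lithium between the carbamate oxygen and a benzyloxy group) | CC(C)N([Si](C)(C)C(C)(C)C)C(=O)Oc1cc(OCc2ccccc2)cc(OCc2ccccc2)c1[Li] | intermediate
18 | 3,5-bis(benzyloxy)-2-(trimethylsilyl)phenyl N-[tert-butyl(dimethyl)silyl]-N-(propan-2-yl)carbamate | CC(C)N([Si](C)(C)C(C)(C)C)C(=O)Oc1cc(OCc2ccccc2)cc(OCc2ccccc2)c1[Si](C)(C)C | intermediate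
19 | 3,5-bis(benzyloxy)-2-(trimethylsilyl)phenyl N-(propan-2-yl)carbamate | CC(C)NC(=O)Oc1cc(OCc2ccccc2)cc(OCc2ccccc2)c1[Si](C)(C)C | intermediate
20 | 3,5-bis(benzyloxy)-2-(trimethylsilyl)phenol | Oc1cc(OCc2ccccc2)cc(OCc2ccccc2)c1[Si](C)(C)C | intermediate
21 | 3,5-bis(benzyloxy)-2-(trimethylsilyl)phenyl trifluoromethanesulfonate | C[Si](C)(C)c1c(OCc2ccccc2)cc(OCc2ccccc2)cc1OS(=O)(=O)C(F)(F)F | intermediate
22 | 3,5-bis(benzyloxy)benzyne (1,2-didehydro-3,5-bis(benzyloxy)benzene) | C1#CC(OCc2ccccc2)=CC(OCc2ccccc2)=C1 | intermediate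
23 | benzocyclobutenol adduct (present as its cesium alkoxide; carbinol carbon bears the tetralinyl group, the neighbouring ring carbon bears the pyranone; the two new ring centres are formed as a mixture and are not defined) | C[C@@]1(OCOCc2ccccc2)CCc2c(OCc3ccccc3)cc(OCc3ccccc3)cc2[C@@H]1C1(O)C(c2cc(OCc3ccccc3)cc(=O)o2)c2cc(OCc3ccccc3)cc(OCc3ccccc3)c12 | intermediate
24 | 4-(benzyloxy)-6-{3,5-bis(benzyloxy)-2-[(1S,2R)-5,7-bis(benzyloxy)-2-[(benzyloxy)methoxy]-2-methyl-1,2,3,4-tetrahydronaphthalene-1-carbonyl]benzyl}-2H-pyran-2-one | C[C@@]1(OCOCc2ccccc2)CCc2c(OCc3ccccc3)cc(OCc3ccccc3)cc2[C@@H]1C(=O)c1c(OCc2ccccc2)cc(OCc2ccccc2)cc1Cc1cc(OCc2ccccc2)cc(=O)o1 | intermediate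
25 | C1 benzylic alcohol of 24 (target numbering; both C1 epimers, centre not defined) | C[C@@]1(OCOCc2ccccc2)CC(O)c2c(OCc3ccccc3)cc(OCc3ccccc3)cc2[C@@H]1C(=O)c1c(OCc2ccccc2)cc(OCc2ccccc2)cc1Cc1cc(OCc2ccccc2)cc(=O)o1 | intermediate
26 | (3R,4S)-6,8-bis(benzyloxy)-4-{2,4-bis(benzyloxy)-6-{[4-(benzyloxy)-2-oxo-2H-pyran-6-yl]methyl}benzoyl}-3-[(benzyloxy)methoxy]-3-methyl-3,4-dihydronaphthalen-1(2H)-one | C[C@@]1(OCOCc2ccccc2)CC(=O)c2c(OCc3ccccc3)cc(OCc3ccccc3)cc2[C@@H]1C(=O)c1c(OCc2ccccc2)cc(OCc2ccccc2)cc1Cc1cc(OCc2ccccc2)cc(=O)o1 | intermediate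
27 | O3-hydroxymethyl hemiformal of the target | C[C@@]1(OCO)CC(=O)c2c(O)cc(O)cc2[C@@H]1C(=O)c1c(O)cc(O)cc1Cc1cc(O)cc(=O)o1 | intermediate
28 | (3R,4S)-4-{2,4-dihydroxy-6-[(4-hydroxy-2-oxo-2H-pyran-6-yl)methyl]benzoyl}-3,6,8-trihydroxy-3-methyl-3,4-dihydronaphthalen-1(2H)-one | C[C@@]1(O)CC(=O)c2c(O)cc(O)cc2[C@@H]1C(=O)c1c(O)cc(O)cc1Cc1cc(O)cc(=O)o1 | target

**Count**

Total steps: 14. Longest linear sequence: 10 steps (steps 1 to 5, 7, 8, 12, 13, 14).

**Steps most likely to fail**

Step 12. The aryl anion may be protonated before it closes onto the hindered ketone (plain α-arylation), the extended enolate may be arylated at oxygen or at the pyranone ring carbons, and fluoride may cause epimerisation at C4 or β-elimination of the benzyloxymethoxy group. The fallback uses the established β-keto ester version and builds ring D afterwards; it sets out from 8 and returns at 24. Lactone 8 is opened with the lithium enolate of allyl acetate (LiN(iPr)2, THF, −78 °C) to give allyl 3-[(1S,2R)-5,7-bis(benzyloxy)-2-hydroxy-2-methyl-1,2,3,4-tetrahydronaphthalen-1-yl]-3-oxopropanoate F1, which is protected as in step 8 to give the benzyloxymethyl ether F2. Acyl-alkylation of aryne 22 (from 21, CsF, MeCN) with this β-keto ester gives the allyl arylacetate F3. Deallylation with zerovalent palladium (Pd(PPh3)4, morpholine) gives the arylacetic acid F4. Activation with 1,1'-carbonyldiimidazole and addition of the dianion of tert-butyl acetoacetate gives the tert-butyl 3,5-dioxohexanoate F5. Thermolysis (toluene, 110 °C) closes the 4-hydroxy-2-pyranone F6 through the acylketene, and Mitsunobu benzylation as in step 6 gives 24.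

Step 13. Loss of a C2 proton from the C1 cation followed by further dehydrogenation, oxidative cleavage of benzyl ethers, or incomplete site selectivity may erode the late oxidation. The fallback moves the oxidation to the simplest substrate and carries the ketone through; it sets out from 8 and returns at 26. Lactone 8 is oxidised with DDQ in wet dioxane to the C1-keto β-lactone F7. This is opened with lithiated pyranone 11 at −78 °C as in step 7 to give the keto hydroxy ketone F8, which is protected as in step 8 to give the benzyloxymethyl ether F9. The aryne insertion with 21 is then run under the mildest fluoride conditions (KF, 18-crown-6, THF, rt) to limit β-elimination, and gives 26 directly.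

Step 5. Closure of the six-membered ring may be slow relative to intermolecular acylation or ketene dimerisation, facial selectivity may be insufficient, and the β-lactone may decarboxylate. The fallback changes both the ring closure and the source of enantiopurity; it sets out from 6 and returns at 8. Acid 6 is converted (PhSH, N,N'-dicyclohexylcarbodiimide, 4-(dimethylamino)pyridine cat.) to the S-phenyl thioester F10. Its lithium enolate (LiN(SiMe3)2, THF, −78 to 0 °C) undergoes intramolecular aldol addition to the methyl ketone, and the aldolate lactonises with loss of thiophenolate to give the racemic cis β-lactone, that is 8 together with its enantiomer F11. Preparative chromatography on a chiral stationary phase then delivers 8.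

**Further compounds**

F1 | step 12 | allyl 3-[(1S,2R)-5,7-bis(benzyloxy)-2-hydroxy-2-methyl-1,2,3,4-tetrahydronaphthalen-1-yl]-3-oxopropanoate | C[C@@]1(O)CCc2c(OCc3ccccc3)cc(OCc3ccccc3)cc2[C@@H]1C(=O)CC(=O)OCC=C
F2 | step 12 | benzyloxymethyl ether of F1 | C[C@@]1(OCOCc2ccccc2)CCc2c(OCc3ccccc3)cc(OCc3ccccc3)cc2[C@@H]1C(=O)CC(=O)OCC=C
F3 | step 12 | allyl 2-{3,5-bis(benzyloxy)-2-[(1S,2R)-5,7-bis(benzyloxy)-2-[(benzyloxy)methoxy]-2-methyl-1,2,3,4-tetrahydronaphthalene-1-carbonyl]phenyl}acetate | C[C@@]1(OCOCc2ccccc2)CCc2c(OCc3ccccc3)cc(OCc3ccccc3)cc2[C@@H]1C(=O)c1c(OCc2ccccc2)cc(OCc2ccccc2)cc1CC(=O)OCC=C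
F4 | step 12 | arylacetic acid from F3 | C[C@@]1(OCOCc2ccccc2)CCc2c(OCc3ccccc3)cc(OCc3ccccc3)cc2[C@@H]1C(=O)c1c(OCc2ccccc2)cc(OCc2ccccc2)cc1CC(=O)O
F5 | step 12 | tert-butyl 6-aryl-3,5-dioxohexanoate from F4 | C[C@@]1(OCOCc2ccccc2)CCc2c(OCc3ccccc3)cc(OCc3ccccc3)cc2[C@@H]1C(=O)c1c(OCc2ccccc2)cc(OCc2ccccc2)cc1CC(=O)CC(=O)CC(=O)OC(C)(C)C
F6 | step 12 | 4-hydroxy-2-pyranone analogue of 24 (ring D hydroxyl free) | C[C@@]1(OCOCc2ccccc2)CCc2c(OCc3ccccc3)cc(OCc3ccccc3)cc2[C@@H]1C(=O)c1c(OCc2ccccc2)cc(OCc2ccccc2)cc1Cc1cc(O)cc(=O)o1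
F7 | step 13 | C1-keto analogue of β-lactone 8 | C[C@@]1(OC2=O)CC(=O)c3c(OCc4ccccc4)cc(OCc4ccccc4)cc3[C@@H]12
F8 | step 13 | C1-keto analogue of hydroxy ketone 12 | C[C@@]1(O)CC(=O)c2c(OCc3ccccc3)cc(OCc3ccccc3)cc2[C@@H]1C(=O)Cc1cc(OCc2ccccc2)cc(=O)o1
F9 | step 13 | C1-keto analogue of 13 | C[C@@]1(OCOCc2ccccc2)CC(=O)c2c(OCc3ccccc3)cc(OCc3ccccc3)cc2[C@@H]1C(=O)Cc1cc(OCc2ccccc2)cc(=O)o1
F10 | step 5 | S-phenyl 2-[3,5-bis(benzyloxy)-2-(3-oxobutyl)phenyl]ethanethioate | O=C(Cc1cc(OCc2ccccc2)cc(OCc2ccccc2)c1CCC(C)=O)Sc1ccccc1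
F11 | step 5 | enantiomer of 8, the (3S,4R)-β-lactone | C[C@]1(OC2=O)CCc3c(OCc4ccccc4)cc(OCc4ccccc4)cc3[C@H]12
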